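The readings were generated by integration with made-up constants; the scatter is artificial.

Set the time a ring survives beside the time it spends in the vessel.

| flask | substrate | remark | time |
|---|---|---|---|
| north-west | 20 mM | run made earlier |  |
| east | 13 mM | run made earlier |  |
| north-east | 30 mM | run made earlier |  |
| spring | 20 mM | a single well-mixed tank run continuously and read at steady state, 1.5 h in it on average |  |
| dusk | 20 mM | a tube with plug flow, the mixed feed as stated, residence time 1.5 h | 1.5 h |
| winter | 20 mM | everything together in a closed stirred flask, run for 1.5 h | 1.5 h |

| run | time / min | ring / % | substrate / % |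
|---|---|---|---|
| north-west | 3.00 | 24.8 | 52.3 |
| north-west | 8.00 | 44.5 | 23.2 |
| north-west | 15.0 | 53.2 | 9.8 |
| north-west | 25.0 | 54.4 | 5.0 |
| north-west | 30.0 | 53.3 | 3.6 |
| north-west | 40.0 | 49.1 | 2.6 |
| north-west | 50.0 | 45.7 | 2.2 |
| east | 12.0 | 55.7 | 15.7 |
| east | 25.0 | 59.0 | 4.6 |
| east | 40.0 | 53.2 | 2.9 |
| east | 50.0 | 49.2 | 1.8 |
| east | 60.0 | 45.1 | 1.1 |
| east | 80.0 | 36.7 | 1.5 |
| east | 90.0 | 33.4 | 1.3 |
| north-east | 5.00 | 33.3 | 31.0 |
| north-east | 15.0 | 46.0 | 9.7 |
| north-east | 25.0 | 48.5 | 4.1 |
| north-east | 40.0 | 45.6 | 2.9 |
| north-east | 50.0 | 42.7 | 2.2 |
| north-east | 80.0 | 35.1 | 1.7 |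
| north-east | 90.0 | 33.6 | 2.0 |

(readings scatter by 0.5 percentage points)

- in percentages every species weighs as the substrate in it: one open dimer or side product counts as two
- the stated concentrations are those of everything mixed, before any reaction; amounts are the same in each set-up
- on the list of suspects stand: substrate + ring -> side product; substrate -> ring; ring -> over-reaction product; 2 substrate <-> open dimer
- the earlier runs were made in a closed, stirred flask

- the set-up with the highest amount of ring at the outlet or at the end, in percent of the substrate put in ("none" if the first two lie within 2 percentage points) (spring / dusk / winter / none)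
- amount of ring at the outlet or at the end, in percent of the substrate put in, spring
- amount of ring at the outlet or at the end, in percent of the substrate put in, dusk
- amount of ring at the outlet or at the end, in percent of the substrate put in, winter

I took the ring's net fall in the east and north-east runs from 50.0 min to 90.0 min; those flasks still read 1.3 % and 2.0 % substrate at the end of that stretch, so the fall is loss less any new ring, not the loss step by itself. The mean of their two slopes gave a fade time, the mean time for ring to fall on balance by a factor e in the late part of a run, of 128 min. Against 1.5 h that made a ratio of 0.705.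

For winter I took the mean of the two readings at 90.0 min, 33.4 % and 33.6 %, from charges on either side of the winter charge, which gave 33.5 %. In the dusk tube each parcel lives as a closed flask for 1.5 h, so I expected the same there.

In the spring tank the stays spread about their mean, so survival is one over one plus the ratio, not e to minus the ratio. Assuming equal ring made, that multiplied winter by 1.19, giving 39.8 %.

The forecast, slightly above me, named spring, with 40.5 % there and 34.5 % and 34.5 % for dusk and winter, because “backmixing shields some ring from over-reaction”.

The flask gave 39.6 % for spring, 33.3 % for dusk and 33.3 % for winter, so spring leads.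

    substrate + ring → side product (k = 3.18 L mol⁻¹ h⁻¹)
    substrate → ring (k = 7.30 h⁻¹)
    ring → over-reaction product (k = 0.806 h⁻¹)
    2 substrate ⇌ open dimer (K = 276 L mol⁻¹, k = 211 L mol⁻¹ h⁻¹)

The spring-to-winter ratio came to 1.19, beside my 1.19. Carried to winter at 1.81 h, the fade time takes off 4.6 percentage points, where that flask has moved by 5 points. Ring's half-life by loss to over-reaction product alone is 0.86 h, shorter than the 1.48 h that my net fade time makes and shorter than the 11 h by loss to side product alone at the winter charge. That second time is long against the winter flask's 1.5 h.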